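The constants are made up, and the outcome is calculated.

Slowness is the usual complaint about a reaction, and the bench answer is heat: a warmer flask should hold more product sooner. These flasks test that rule on the target.

the same everywhere: substrate 0.050 M; time 40 s
- delta: temperature 25 °C
- eta: temperature 50 °C
- alpha: at 50 °C until 12 s, from then on at 0 °C
- gamma: temperature 0 °C

    2 substrate → target (k1 = 1.1 L mol⁻¹ s⁻¹, Ea1 = 37.0 kJ mol⁻¹)
    target → over-reaction product (k2 = 0.036 s⁻¹, Ea2 = 81.0 kJ mol⁻¹)
    (constants at 25 °C)

- a species is counted by the substrate in it: one target or over-reaction product counts as two
- a doubled species enters its step squared and goes two at a time
- the constants hold at 25 °C; other temperatures follow from the activation energies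

- which flask leads in amount of target, in percent of the substrate charged ("all alike" within 1.5 percentage points) (delta / eta / alpha / gamma / all alike)
- how much target is there at the end, in percent of the substrate charged: delta
- how much target is there at the end, in percent of the substrate charged: eta
- how much target is there at the end, in percent of the substrate charged: alpha
- how much target is there at the end, in percent of the substrate charged: gamma

For substrate the rule works: its first half-life is 2.87 s in eta against 35.6 s in gamma. But from gamma to eta the second step speeds up by a factor of 250 and the first by 12. The lifetime of the target therefore shrinks from 553 s in gamma to 2.22 s in eta.

The rule's border is the number of target lifetimes inside the run, time over lifetime. That number is 0.0724 in gamma, so loss is small and the target nearly tracks the substrate converted, with a ceiling of 52.9%. In eta it is 18.0, so this reckoning sets the target of eta near the level where making equals using: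

fraction of substrate left = 1 / (1 + time / half-life) = 6.68%

target share = (target lifetime / substrate half-life) × (fraction left, squared) = 0.346%

This second line is the standing share, the steady-state approximation: the percentage of target that the present making rate can hold up against its lifetime.

Delta has 1.44 lifetimes, and for it the standing share gives 10.5% and the substrate converted gives 81.5%. This hand reckoning therefore does not rank delta against gamma, and it leaves alpha unreckoned.

The forecast goes further. It names gamma as the leader, with 29.3% for delta, 0.39% for eta, 6.8% for alpha and 50.6% for gamma. For eta its figure stands above the standing share of 0.346%, and its ground there is that “target is quasi-steady by 40 s”.

The simulation gives gamma as the leader, with 29.3% for delta, 0.389% for eta, 6.83% for alpha and 50.6% for gamma.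

Eta holds 0.389% of target against the standing share of 0.346%, and its ratio of making to using reads 0.889 at 40.0 s. The target in eta is still being made slower than it is used. The neighbouring flask is like eta but charged with 0.013 M of substrate, which makes the half-life 11.0 s. The fraction left is then 21.6% and the standing share 0.942%. That flask reads 22% of substrate and 1.03% of target, more than eta.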